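(The earlier runs and the new flask are simulated for substances that don't exist, and the scatter is random.)

Watch the lead.

| setting | oak | cedar | maple | Tuesday's | Saturday's |
|---|---|---|---|---|---|
| G | 0.23 M | 0.52 M | 0.35 M | 0.35 M | 0.35 M |
| Q | 1.2 equiv | 1.2 equiv | 2.4 equiv | 1.20 equiv | 1.20 equiv |
| remark | run made earlier | run made earlier | run made earlier |  |  |
| time |  |  |  | 20 min | 40 min |

| run | time / min | E / % | G / % | X / % | D / % |
|---|---|---|---|---|---|
| oak | 1.33 | 0 | 95.7 | 2.4 | 3.8 |
| oak | 4.00 | 0 | 89.7 | 5.0 | 8.0 |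
| oak | 6.00 | 1.1 | 83.3 | 6.4 | 11.0 |
| oak | 10.0 | 1.0 | 76.0 | 7.8 | 12.3 |
| oak | 15.0 | 2.5 | 71.3 | 14.4 | 12.0 |
| oak | 20.0 | 3.8 | 67.1 | 16.8 | 11.7 |
| oak | 25.0 | 5.5 | 61.3 | 20.8 | 10.4 |
| cedar | 1.33 | 0.1 | 92.1 | 2.7 | 6.2 |
| cedar | 4.00 | 0 | 80.6 | 3.1 | 13.4 |
| cedar | 6.00 | 2.9 | 73.8 | 7.5 | 14.9 |
| cedar | 10.0 | 3.9 | 65.5 | 8.7 | 15.8 |
| cedar | 15.0 | 7.0 | 59.2 | 12.2 | 18.0 |
| cedar | 20.0 | 12.2 | 52.4 | 15.6 | 16.3 |
| cedar | 25.0 | 12.0 | 48.9 | 16.8 | 14.3 |
| maple | 5.00 | 1.8 | 71.5 | 4.8 | 20.9 |
| maple | 10.0 | 7.3 | 58.2 | 6.8 | 20.9 |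
| maple | 15.0 | 15.4 | 47.5 | 10.5 | 19.1 |
| maple | 20.0 | 21.1 | 42.4 | 14.6 | 17.3 |
| maple | 25.0 | 23.1 | 36.3 | 15.8 | 17.2 |

(each reading ± 1 percentage point)

- a reading of E is of its free form alone

* which of these there is most of at the end, counted by the G in it, Tuesday's (G / X / D / E)
* which of these there is most of at the end, counted by the G in it, Saturday's (G / X / D / E)
* final amount of the leader among these, as a percentage of the G charged, in Tuesday's
* final amount of the leader among these, as a percentage of the G charged, in Saturday's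

1. Turn the question round: for G to lose the lead, another species must pass it by the end. The nearest rival is X: at 25.0 min, summed over oak and cedar, the readings show more X than D or E.

2. The charge of G in Tuesday's flask, 0.35 M, stands close to the geometric middle of oak and cedar, 0.346 M, with the same equivalents of Q, so we average those two runs. At 20 min they give G 59.7% and X 16.2% of the charge.

3. Between 10.0 min and 25.0 min, G fell in these runs at a mean fractional rate of 0.0169 min⁻¹. A share 0.674 of the G lost appeared as X, a selectivity as read.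

4. If that rate and share hold, X meets G when G has come down to 33.7%. That gives 53.8 min, the crossing time, our estimate of the moment at which X draws level with G and the lead changes hands. Saturday's 40 min stands 13.8 min before it, with G near 42.6% and X near 27.8%. So we expect G to lead in both flasks.

5. With the same share held, for the crossing to fall at 40 min, G would have to fall at 0.0286 min⁻¹, which is 1.69 times our rate and faster than the rate read from cedar, 0.0195 min⁻¹.

6. The forecast names G at 60% in Tuesday's and G at 46% in Saturday's, holding that “X grows at nearly the same fractional rate in all runs”, and its Saturday's figure stands above our 42.6%.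

7. The flasks give G in the lead at 59.9% in Tuesday's and G at 45.2% in Saturday's.

    Q + D ⇌ L (K = 3.10 L mol⁻¹, k = 0.120 L mol⁻¹ min⁻¹)
    L → E (k = 0.430 min⁻¹)
    E ⇌ J (K = 0.240, k = 0.0680 min⁻¹)
    G + Q ⇌ D (K = 0.920 L mol⁻¹, k = 0.100 L mol⁻¹ min⁻¹)
    G → X (k = 0.0110 min⁻¹)

At the start of Tuesday's flask, the forward step of G and Q into D used G faster than the step into X, by a factor of 3.8. Taken up from Saturday's 45.2% of G and 27.7% of X with the same rate and share, the crossing time comes to 55.5 min. Tuesday's flask left until 80 min, later than that, holds more X than G, 43.2% against 26.8%.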